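## Retrosynthetic overview

1. Target ⇒ bis-tiglate enone lacking the C6 hydroxyl: the C6–OH goes in last by Rubottom oxidation of the cross-conjugated silyl dienol ether, anti to the C5 isopropyl group.
2. Bis-tiglate ⇒ 4-tigloyloxy-5-isopropylcyclohex-2-enone: the C2–CH2O bond comes from a Morita–Baylis–Hillman reaction with formaldehyde, followed by esterification with tigloyl chloride.
3. That enone ⇒ (E)-4-methylpent-2-enal + tert-butyl acetoacetate + ditigloyl peroxide in one pot: amine-catalysed Michael addition (C5–C6 bond, sets C5), enamine α-tigloyloxylation (C4–O bond, sets C4 cis to isopropyl), then acid aldol condensation/decarboxylation (C2=C3).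
4. Ditigloyl peroxide ⇒ two molecules of tigloyl chloride + H2O2.
5. Ring order: the only ring, the cyclohexenone, is closed once, in the last stage of the one-pot step.

Assumption: Tig = tigloyl = (E)-2-methylbut-2-enoyl; ring positions follow cyclohex-2-en-1-one numbering (C1 = C=O, C2 bears CH2OTig, C4 OTig, C5 isopropyl, C6 OH); both enantiomers of the silyl prolinol catalyst are taken as commercial.

The target is (4S,5R,6R): the C4 ester is cis to the C5 isopropyl group and the C6 hydroxyl is trans to it; both esters are tiglates (E).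

## Route

Step 1
Reactants: 1 tigloyl chloride [(E)-2-methylbut-2-enoyl chloride], 2 equiv
Product: 2 bis[(E)-2-methylbut-2-enoyl] peroxide (ditigloyl peroxide)
Conditions: 30% aq. H2O2 (0.5 equiv relative to 1), NaOH, Et2O/H2O, 0 °C (kept cold, not heated or dried hard)
Reagents that add atoms: hydrogen peroxide, OO; tigloyl chloride (the second equivalent of 1), C/C=C(\C)C(=O)Cl
Why: Schotten–Baumann double acylation of hydrogen peroxide by two molecules of the acid chloride, as in the standard preparation of dibenzoyl peroxide; a conjugated diacyl peroxide of this kind is isolable, and no stereocentre or alkene geometry is touched.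

Step 2
Reactants: 3 (E)-4-methylpent-2-enal; 4 tert-butyl acetoacetate; 2 ditigloyl peroxide
Product: 8 (4S,5S)-5-isopropyl-4-tigloyloxycyclohex-2-en-1-one, via Michael adduct 5 (not isolated), via acyloxy aldehyde 6 (not isolated), via cyclised keto ester 7 (not isolated)
Conditions: (R)-2-{bis[3,5-bis(trifluoromethyl)phenyl](trimethylsilyloxy)methyl}pyrrolidine (10 mol %), PhCO2H (10 mol %), toluene, rt; then 2 (1.05 equiv), hydroquinone (10 mol %), THF, 0 °C; then TsOH·H2O (30 mol %), toluene, 70 °C
Reagents that add atoms: none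
Why: Proposed new method: an iminium–enamine relay in which the (R)-prolinol silyl ether forms the E-iminium ion of 3 and sends the keto ester to the unshielded face of the β-carbon (sets C5), the E-enamine so formed, shielded on the same face by the C(Ar)2OSiMe3 group, attacks the O–O bond of 2 by displacement at oxygen (sets C4; net syn addition across the enal, which maps onto the cis C4–O/C5–isopropyl relationship in the ring), and acid then closes the ring by aldol condensation of the methyl ketone onto the aldehyde and removes the tert-butyl ester by decarboxylation; the closest known reactions are the amine-catalysed Michael/aldol-condensation/decarboxylation route to 5-substituted cyclohex-2-enones, the amine-catalysed α-benzoyloxylation of aldehydes with dibenzoyl peroxide and iminium–enamine cascades ending in α-halogenation or α-amination, and what is new is the C–C then C–O relay with a diacyl peroxide and the use of an α,β-unsaturated diacyl peroxide as the acyloxy donor.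

Step 3
Reactants: 8 (4S,5S)-5-isopropyl-4-tigloyloxycyclohex-2-en-1-one
Product: 9 (4R,5S)-2-(hydroxymethyl)-5-isopropyl-4-tigloyloxycyclohex-2-en-1-one
Conditions: 37% aq. HCHO, imidazole (20 mol %), 1 M aq. NaHCO3, THF, rt
Reagents that add atoms: formaldehyde, C=O
Why: Morita–Baylis–Hillman reaction, in which imidazole adds reversibly at C3, the enolate takes up formaldehyde at C2 and loss of imidazole restores the enone; no stereocentre is formed and the near-neutral medium leaves C4 and the tiglate alone (the C4 descriptor changes from S to R only because the CIP priorities change).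

Step 4
Reactants: 9 (4R,5S)-2-(hydroxymethyl)-5-isopropyl-4-tigloyloxycyclohex-2-en-1-one; 1 tigloyl chloride
Product: 10 (4R,5S)-5-isopropyl-4-tigloyloxy-2-(tigloyloxymethyl)cyclohex-2-en-1-one
Conditions: pyridine, CH2Cl2, 0 °C to rt
Reagents that add atoms: none
Why: Simple acylation of the primary allylic alcohol with an acid chloride; pyridine is used without DMAP so that no strongly nucleophilic amine can attack the allylic ester product in an SN2′ sense.

Step 5
Reactants: 10 (4R,5S)-5-isopropyl-4-tigloyloxy-2-(tigloyloxymethyl)cyclohex-2-en-1-one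
Product: 14 (4S,5R,6R)-6-hydroxy-5-isopropyl-4-tigloyloxy-2-(tigloyloxymethyl)cyclohex-2-en-1-one, via silyl dienol ether 11 (not isolated), via silyloxy epoxide 12 (not isolated), via silyloxy ketone 13 (not isolated)
Conditions: TMSOTf, Et3N, CH2Cl2, −78 to 0 °C; crude 11, mCPBA, CH2Cl2, −20 °C; then aq. citric acid, THF, rt
Reagents that add atoms: 3-chloroperoxybenzoic acid, OOC(=O)c1cccc(Cl)c1; trimethylsilyl trifluoromethanesulfonate, C[Si](C)(C)OS(=O)(=O)C(F)(F)F (its SiMe3 group is carried only in 11, 12 and 13)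
Why: Rubottom oxidation, in which soft enolisation of the enone gives the cross-conjugated 2-silyloxy diene on the C6 side, the peracid epoxidises this most electron-rich double bond from the face opposite the C5 isopropyl and the C4 ester (sets C6, OH trans to isopropyl), and silyl migration and hydrolysis give the α′-hydroxy enone while the conjugated tiglate alkenes stay untouched.

## Compound list

1 | tigloyl chloride, (E)-2-methylbut-2-enoyl chloride | C/C=C(\C)C(=O)Cl | starting material
2 | bis[(E)-2-methylbut-2-enoyl] peroxide (ditigloyl peroxide) | C/C=C(\C)C(=O)OOC(=O)/C(C)=C/C | intermediate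
3 | (E)-4-methylpent-2-enal | CC(C)/C=C/C=O | starting material
4 | tert-butyl acetoacetate (tert-butyl 3-oxobutanoate) | CC(=O)CC(=O)OC(C)(C)C | starting material
5 | tert-butyl (3R)-2-acetyl-3-isopropyl-5-oxopentanoate (C2 epimers) | O=CC[C@H](C(C)C)C(C(C)=O)C(=O)OC(C)(C)C | intermediate (not isolated)
6 | tert-butyl (3R,4R)-2-acetyl-3-isopropyl-5-oxo-4-tigloyloxypentanoate (C2 epimers) | O=C[C@H](OC(=O)/C(C)=C/C)[C@H](C(C)C)C(C(C)=O)C(=O)OC(C)(C)C | intermediate (not isolated)
7 | tert-butyl (5S,6R)-6-isopropyl-2-oxo-5-tigloyloxycyclohex-3-ene-1-carboxylate (C1 epimers) | O=C1C=C[C@H](OC(=O)/C(C)=C/C)[C@H](C(C)C)C1C(=O)OC(C)(C)C | intermediate (not isolated)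
8 | (4S,5S)-5-isopropyl-4-tigloyloxycyclohex-2-en-1-one | O=C1C=C[C@H](OC(=O)/C(C)=C/C)[C@H](C(C)C)C1 | intermediate
9 | (4R,5S)-2-(hydroxymethyl)-5-isopropyl-4-tigloyloxycyclohex-2-en-1-one | OCC1=C[C@H](OC(=O)/C(C)=C/C)[C@H](C(C)C)CC1=O | intermediate
10 | (4R,5S)-5-isopropyl-4-tigloyloxy-2-(tigloyloxymethyl)cyclohex-2-en-1-one | C/C=C(\C)C(=O)OCC1=C[C@H](OC(=O)/C(C)=C/C)[C@H](C(C)C)CC1=O | intermediate
11 | [(3R,4R)-4-isopropyl-3-tigloyloxy-6-(trimethylsilyloxy)cyclohexa-1,5-dien-1-yl]methyl tiglate (cross-conjugated silyl dienol ether of 10) | C/C=C(\C)C(=O)OCC1=C[C@H](OC(=O)/C(C)=C/C)[C@H](C(C)C)C=C1O[Si](C)(C)C | intermediate (not isolated)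
12 | C1–C6 epoxide of 11 (C1 bears OSiMe3; oxirane oxygen on the ring face opposite the isopropyl group) | C/C=C(\C)C(=O)OCC1=C[C@H](OC(=O)/C(C)=C/C)[C@H](C(C)C)[C@H]2O[C@@]12O[Si](C)(C)C | intermediate (not isolated)
13 | (4S,5S,6R)-5-isopropyl-4-tigloyloxy-2-(tigloyloxymethyl)-6-(trimethylsilyloxy)cyclohex-2-en-1-one | C/C=C(\C)C(=O)OCC1=C[C@H](OC(=O)/C(C)=C/C)[C@H](C(C)C)[C@@H](O[Si](C)(C)C)C1=O | intermediate (not isolated)
14 | (4S,5R,6R)-6-hydroxy-5-isopropyl-4-tigloyloxy-2-(tigloyloxymethyl)cyclohex-2-en-1-one (CNP0326914.1) | C/C=C(\C)C(=O)OCC1=C[C@H](OC(=O)/C(C)=C/C)[C@H](C(C)C)[C@@H](O)C1=O | target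

## Step count and risks

Total steps: 5. Longest linear sequence: 5 (1 → 2 → 8 → 9 → 10 → 14; 4 steps counted from 3 or 4).

Steps most likely to fail:

Step 2 (the new relay). The peroxide may acyloxylate the catalyst nitrogen or the keto-ester carbon instead of the enamine. The Michael adduct may rest as its cyclic hemiacetal and form the enamine slowly, and the enamine step may give poor diastereocontrol. The hot acid stage may erode C4, cause acyl migration, or eliminate tiglic acid toward 3-isopropylphenol. The fallback uses known chemistry and sets out from 3 and 4. The same amine-catalysed Michael addition to 5, followed directly by TsOH·H2O in toluene at 80 °C, gives, through tert-butyl (6R)-6-isopropyl-2-oxocyclohex-3-ene-1-carboxylate F1 (not isolated), (5S)-5-isopropylcyclohex-2-en-1-one F2. Isopropenyl acetate with catalytic TsOH at reflux gives the linear dienyl acetate (5S)-5-isopropylcyclohexa-1,3-dien-1-yl acetate F3. mCPBA attacks the terminal C3=C4 bond anti to the isopropyl group to give the 3,4-epoxide of the dienyl acetate F4. This opens on aqueous work-up, with loss of the acetyl group, to (4R,5S)-4-hydroxy-5-isopropylcyclohex-2-en-1-one F5. Mitsunobu esterification with tiglic acid (PPh3, DIAD, THF, 0 °C) inverts C4 and comes back to the route at 8.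

Step 5 (late Rubottom oxidation). Enolisation may go toward C4 instead of C6, and the allylic ester at C2 may suffer SN2′ attack under the silylation conditions. The fallback sets out from 8 and installs the C6 oxygen before the sensitive ester is present. The kinetic enolate (LiN(SiMe3)2, THF, −78 °C) is oxidised with 2-(phenylsulfonyl)-3-phenyloxaziridine, anti to isopropyl, to give (4S,5R,6R)-6-hydroxy-5-isopropyl-4-tigloyloxycyclohex-2-en-1-one F7. Et3SiCl and imidazole give (4S,5S,6R)-5-isopropyl-4-tigloyloxy-6-(triethylsilyloxy)cyclohex-2-en-1-one F8. The conditions of step 3 give (4S,5S,6R)-2-(hydroxymethyl)-5-isopropyl-4-tigloyloxy-6-(triethylsilyloxy)cyclohex-2-en-1-one F9. Compound 1 and pyridine give (4S,5S,6R)-5-isopropyl-4-tigloyloxy-2-(tigloyloxymethyl)-6-(triethylsilyloxy)cyclohex-2-en-1-one F10. HF·pyridine in THF at 0 °C removes the silyl group and comes back to the route at 14.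

Step 3 (Morita–Baylis–Hillman reaction next to a γ-acyloxy group). The reaction may be slow for steric reasons, or the amine may cleave or shift the C4 ester. The fallback sets out from 8. Iodine and pyridine in CH2Cl2 give (4R,5S)-2-iodo-5-isopropyl-4-tigloyloxycyclohex-2-en-1-one F6. Stille coupling with Bu3SnCH2OH (Pd(PPh3)4, CuI, NMP, 50 °C) comes back to the route at 9.

## Further compounds

F1 | step 2 | tert-butyl (6R)-6-isopropyl-2-oxocyclohex-3-ene-1-carboxylate (C1 epimers) | O=C1C=CC[C@H](C(C)C)C1C(=O)OC(C)(C)C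
F2 | step 2 | (5S)-5-isopropylcyclohex-2-en-1-one | O=C1C=CC[C@H](C(C)C)C1
F3 | step 2 | (5S)-5-isopropylcyclohexa-1,3-dien-1-yl acetate | CC(=O)OC1=CC=C[C@H](C(C)C)C1
F4 | step 2 | 3,4-epoxide of the dienyl acetate (oxirane oxygen anti to isopropyl) | CC(=O)OC1=C[C@H]2O[C@H]2[C@H](C(C)C)C1
F5 | step 2 | (4R,5S)-4-hydroxy-5-isopropylcyclohex-2-en-1-one | O=C1C=C[C@@H](O)[C@H](C(C)C)C1
F6 | step 3 | (4R,5S)-2-iodo-5-isopropyl-4-tigloyloxycyclohex-2-en-1-one | O=C1C(I)=C[C@H](OC(=O)/C(C)=C/C)[C@H](C(C)C)C1
F7 | step 5 | (4S,5R,6R)-6-hydroxy-5-isopropyl-4-tigloyloxycyclohex-2-en-1-one | O=C1C=C[C@H](OC(=O)/C(C)=C/C)[C@H](C(C)C)[C@H]1O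
F8 | step 5 | (4S,5S,6R)-5-isopropyl-4-tigloyloxy-6-(triethylsilyloxy)cyclohex-2-en-1-one | O=C1C=C[C@H](OC(=O)/C(C)=C/C)[C@H](C(C)C)[C@H]1O[Si](CC)(CC)CC
F9 | step 5 | (4S,5S,6R)-2-(hydroxymethyl)-5-isopropyl-4-tigloyloxy-6-(triethylsilyloxy)cyclohex-2-en-1-one | OCC1=C[C@H](OC(=O)/C(C)=C/C)[C@H](C(C)C)[C@@H](O[Si](CC)(CC)CC)C1=O
F10 | step 5 | (4S,5S,6R)-5-isopropyl-4-tigloyloxy-2-(tigloyloxymethyl)-6-(triethylsilyloxy)cyclohex-2-en-1-one | C/C=C(\C)C(=O)OCC1=C[C@H](OC(=O)/C(C)=C/C)[C@H](C(C)C)[C@@H](O[Si](CC)(CC)CC)C1=O
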